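Tally the reagent per litre of the first phase: what stands in the second phase plus what has left it, net of what came back, is always the charge, whatever the first phase does.

    reagent in the reaction phase + target → over-reacted product (k1 = 0.14 M⁻¹ s⁻¹)
    reagent in the reaction phase ⇌ reagent in the second phase, rate k2*([reagent in the reaction phase] - [reagent in the second phase]/K2) per volume of the first phase (K2 = 2.9, k2 = 0.0015 s⁻¹)
    reagent in the reaction phase → decomposed reagent (k3 = 0.012 s⁻¹)
    starting material + reagent in the reaction phase ⇌ target (K4 = 4.8 M⁻¹, k4 = 0.11 M⁻¹ s⁻¹)

starting material 1.6 M; reagent in the second phase 1.44 M; time 30 min; volume of the second phase over the first 0.50

- in the second phase: reagent in the second phase; everything else is in the first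
- charges count per volume of the first phase; a concentration in a rate is the amount of a species over the volume of its own phase; every rate counts per litre of the first phase
- run time (flask): 30 min

- the target standing at 30 min, as a percentage of the starting material charged
- the change that raises the amount of target at 30 min, in percent of the starting material charged most ("none" if none brings more than 2 percentage points) (teal / amber / none)
- amount of target at 30 min, in percent of the starting material charged, after teal

- teal: doubling the transfer coefficient of step 2, all else as stated
- amber: doubling the amount of reagent in the second phase, all else as stated

You can size the outflow before anything reacts. The charge stands in the second phase at 2.88 M, which would balance 0.993 M of reagent in the reaction phase. But decomposition alone has a half-life there of 0.96 min, far shorter than the time the second phase takes to empty, so I take c(reagent in the reaction phase) to stay far below that level and drop the back-flow. The reagent in the second phase, your reservoir, then falls exponentially, with the drain time, volume ratio times partition ratio over transfer coefficient, 16.1 min. The supply to the first phase at any moment is what is left in the reservoir over the drain time.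

Teal doubles the transfer coefficient, so the drain time falls to half. Its supply starts doubled but dies sooner. The zero of the scale is the moment when the two supplies are equal, the drain time times ln(2), 11.2 min.

| Time | Left, flask | Left, teal | Supply, teal over flask |
|---|---|---|---|
| 3.00 min | 83.0% | 68.9% | 1.66 |
| 11.2 min | 49.9% | 24.9% | 1.00 |
| 30 min | 15.5% | 2.41% | 0.310 |

Read down the last column. Teal feeds more than the flask in the first row, and in the second it feeds as much as the flask from a smaller reservoir. In the third it feeds less than the flask. Does the target follow that last row? The target's way back has a half-life of 0.504 min, far shorter than the drain time, so I expect it to move with the present supply, not the total delivered, though not necessarily in proportion. I therefore expect teal to lower the target. In this reckoning amber doubles the supply throughout, but how much of that stands as target is beyond it, and I give no percentage.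

The forecast said 3.3% (range 2.8% to 3.8%), 1.8% after teal (range 1.4% to 2.3%), and best none: “Teal drains the reservoir sooner”, and amber brings “a gain under 2 points”.

The flask gives 3.37%, and 1.98% after teal, a change of −1.4 percentage points; amber brings 0.16 points, less than 2 points, so the best change is none. At 30.0 min the flask's reservoir reads 16.8% of its charge, against 15.5% from the drain time, and c(reagent in the reaction phase) reads 0.0101 M, far below the 0.167 M that balances what is left. The drain time contains no starting material, so it gives the neighbour charged with 0.40 M of starting material the same 15.5%, and that neighbour reads 17.9% at 30.0 min.

(The numbers of this flask come from no measurement; no experiment stands behind them.)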